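**Retrosynthetic overview**
- The two esters go on last (C6 benzoate, then C10 angelate). The C10–O bond comes from α-face epoxidation of a C9=C10 alkene, itself made by reductive transposition of a C10 enone.
- The seven-membered enone comes from a trans-fused 4-methylidene-hydrindene by an oxidative 1,2-alkenyl shift that pulls the exocyclic CH2 into the ring (six → seven).
- The six-membered ring comes from ring-closing metathesis of a triene-diol. The C4 carbinol comes from isopropyl addition to a cyclopentanone.
- C1, C5 and C6 are set in one pot: asymmetric conjugate addition of a dienylalane to 3-methylcyclopentenone, then aldol trapping with acrolein.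
- Ring order: five-membered ring (bought) → six-membered ring (metathesis) → seven-membered ring (expansion).

Assumption: positions use daucane numbering. C1 is the quaternary ring-fusion carbon, C4 the isopropyl carbinol, C5 the ring-fusion CH, C6 the benzoate carbon, C8 the methyl-bearing alkene carbon and C10 the angelate carbon. β is the face of the C1 methyl. The antipode of the chiral carbene ligand is chosen to give (S)-C1.

**Step 1**
Reactants: 1 2-methylbut-1-en-3-yne; 2 3-methylcyclopent-2-en-1-one; 3 acrolein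
Product: 6 (2S,3S)-2-[(1S)-1-hydroxyprop-2-en-1-yl]-3-methyl-3-(3-methylbuta-1,3-dien-2-yl)cyclopentan-1-one, via dienylalane 4 (not isolated), via aluminium enolate 5 (not isolated)
Conditions: 1, iBu2AlH, Ni(dppp)Cl2 (3 mol %), THF, 0 → 22 °C; then 2, Cu(OTf)2 (5 mol %), chiral diphenylethylenediamine-derived sulfonate imidazolinium salt (5 mol %, carbene set free with Ag2O), −30 °C; then 3, −78 °C; aq. Rochelle salt
Reagents that add atoms: none
Why: Nickel-catalysed α-selective hydroalumination gives the internal dienylalane, carbene–copper-catalysed asymmetric conjugate addition sets quaternary C1 under catalyst control, and the regiodefined aluminium enolate adds to acrolein through a closed Zimmerman–Traxler aldol transition state on the face anti to the bulky dienyl group, which places the C5 side chain trans to the dienyl group and gives the anti C5/C6 aldol that the target needs.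

**Step 2**
Reactants: 6 aldol ketone; 7 isopropylmagnesium chloride
Product: 8 (1R,2S,3S)-2-[(1S)-1-hydroxyprop-2-en-1-yl]-3-methyl-3-(3-methylbuta-1,3-dien-2-yl)-1-(propan-2-yl)cyclopentan-1-ol
Conditions: 7 (3 equiv), LaCl3·2LiCl (1 equiv), THF, −78 → −20 °C; aq. NH4Cl
Reagents that add atoms: none
Why: Lanthanide-assisted Grignard 1,2-addition suppresses enolisation and retro-aldol, and the nucleophile enters from the α face, opposite to the adjacent C5 side chain and the pseudo-axial C1 methyl, so the C4 hydroxyl ends β and the isopropyl group α.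

**Step 3**
Reactants: 8 triene-diol
Product: 9 (1R,3aS,7S,7aS)-3a,5-dimethyl-4-methylidene-1-(propan-2-yl)-2,3,3a,4,7,7a-hexahydro-1H-indene-1,7-diol (trans-fused)
Conditions: second-generation Hoveyda–Grubbs catalyst (5 mol %), 1,4-benzoquinone (10 mol %), toluene (2 mM), 80 °C, argon sparge
Reagents that add atoms: none
Why: Ring-closing metathesis starts at the monosubstituted allylic-alcohol olefin and closes on the CH2=C(CH3) terminus of the diene to form C7=C8 in a six-membered ring, because closure on the other terminus would need a trans-fused bicyclo[3.3.0]octene; no stereocentre is touched.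

**Step 4**
Reactants: 9 methylidene-hydrindene diol
Product: 11 (1R,3aS,8S,8aS)-1,8-dihydroxy-3a,6-dimethyl-1-(propan-2-yl)-2,3,3a,7,8,8a-hexahydroazulen-4(1H)-one, via β,γ-enone 10 (not isolated)
Conditions: PhI(OH)OTs (1.1 equiv), 2,6-di-tert-butylpyridine (1.5 equiv), MeCN–H2O 9:1, −20 → 0 °C; then DBU (1 equiv), 23 °C
Reagents that add atoms: water, O
Why: Proposed new method: oxidative ring expansion of a semicyclic 1,3-diene by a 1,2-alkenyl shift, in which the electrophilic trivalent iodine reagent adds to the unhindered exocyclic CH2 (C9), water captures the allyl cation at its tertiary terminus C10 (the 1,2-mode that isoprene shows with electrophile/water), and the β-hydroxyalkyl(phenyl)iodonium loses iodobenzene while the C10–C8 alkenyl bond migrates to C9 under the push of the hydroxyl (semipinacol, with the alkenyl group migrating in preference to quaternary C1), giving the seven-membered β,γ-enone that DBU moves into conjugation; the closest known reaction types are the hydroxy(tosyloxy)iodobenzene ring expansion of methylenecycloalkanes with aryl migration and the Tiffeneau–Demjanov-type homologation of enones with vinyl migration, and no stereocentre is formed or lost.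

**Step 5**
Reactants: 11 seven-membered enone diol
Product: 13 (3R,3aS,4S,6R,8aR)-6,8a-dimethyl-3-(propan-2-yl)-1,2,3,3a,4,5,6,8a-octahydroazulene-3,4-diol, via tosylhydrazone 12 (not isolated)
Conditions: TsNHNH2, AcOH (cat.), EtOH, 60 °C; concentrate; catecholborane (4 equiv), CHCl3, −10 °C; NaOAc·3H2O, reflux
Reagents that add atoms: none
Why: Direct hydride reduction of the C10 ketone would come anti to the axial C1 methyl and give the wrong (β) alcohol, so the enone is taken through tosylhydrazone reduction with alkene transposition (allylic diazene retro-ene), in which hydride adds to C10 from the α face and the β-diazene hands its hydrogen suprafacially to C8 (C8–H β), moving the alkene to C9=C10.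

**Step 6**
Reactants: 13 alkene diol; 14 benzaldehyde
Product: 16 (3R,3aS,4S,6R,8aR)-3-hydroxy-6,8a-dimethyl-3-(propan-2-yl)-1,2,3,3a,4,5,6,8a-octahydroazulen-4-yl benzoate, via benzoyl bromide 15 (not isolated)
Conditions: 14, NBS, AIBN (cat.), PhCF3, 80 °C; cool; then 13, pyridine, DMAP (cat.), CH2Cl2, 0 → 23 °C
Reagents that add atoms: none
Why: Radical bromination turns the aldehyde into the acyl bromide, and DMAP-catalysed esterification then acylates only the secondary C6 hydroxyl because the C4 hydroxyl is tertiary and flanked by isopropyl; no stereocentre changes.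

**Step 7**
Reactants: 16 alkene benzoate
Product: 17 (3R,3aS,4S,6R,7R,8S,8aS)-7,8-epoxy-3-hydroxy-6,8a-dimethyl-3-(propan-2-yl)decahydroazulen-4-yl benzoate (9α,10α-epoxide)
Conditions: mCPBA, NaHCO3, CH2Cl2, 0 °C
Reagents that add atoms: mCPBA (3-chloroperoxybenzoic acid), O=C(OO)c1cccc(Cl)c1
Why: Prilezhaev epoxidation of the only alkene takes place on the α face, anti to the axial C1 methyl next to C10, which fixes the C10–O bond in the α configuration.

**Step 8**
Reactants: 17 epoxide
Product: 19 (3R,3aS,4S,8R,8aS)-3,8-dihydroxy-6,8a-dimethyl-3-(propan-2-yl)-1,2,3,3a,4,5,8,8a-octahydroazulen-4-yl benzoate, via hydroxy selenide 18 (not isolated)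
Conditions: (PhSe)2, NaBH4, EtOH, 23 → 60 °C; then THF, 30 % H2O2, 0 → 23 °C
Reagents that add atoms: none
Why: Epoxide-to-allylic-alcohol conversion by selenide opening and selenoxide syn-elimination: the selenolate opens the epoxide trans-diaxially at C9 (C10 is neopentyl) from the β face, and the C9β selenoxide eliminates with the cis C8–H β set in step 5, giving C8=C9 while the 10α carbinol is untouched.

**Step 9**
Reactants: 19 allylic alcohol; 20 angelic acid
Product: 22 target, (3R,3aS,4S,8R,8aS)-4-benzoyloxy-3-hydroxy-6,8a-dimethyl-3-(propan-2-yl)-1,2,3,3a,4,5,8,8a-octahydroazulen-8-yl (Z)-2-methylbut-2-enoate, via mixed anhydride 21 (not isolated)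
Conditions: 20, 2,4,6-trichlorobenzoyl chloride, Et3N, toluene, 23 °C; then 19, 80 °C
Reagents that add atoms: none
Why: Mixed-anhydride (Yamaguchi-type) esterification run without a nucleophilic amine catalyst transfers the angeloyl group to the only free secondary hydroxyl without Z-to-E isomerisation, and the tertiary C4 hydroxyl stays free.

**Compound list**
1 | 2-methylbut-1-en-3-yne | C=C(C)C#C | starting material
2 | 3-methylcyclopent-2-en-1-one | CC1=CC(=O)CC1 | starting material
3 | acrolein (prop-2-enal) | C=CC=O | starting material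
4 | diisobutyl(3-methylbuta-1,3-dien-2-yl)aluminium | C=C(C)C(=C)[Al](CC(C)C)CC(C)C | intermediate (not isolated)
5 | diisobutylaluminium enolate (C4–O–Al, C4=C5) of (S)-3-methyl-3-(3-methylbuta-1,3-dien-2-yl)cyclopentanone | C=C(C)C(=C)[C@@]1(C)CCC(O[Al](CC(C)C)CC(C)C)=C1 | intermediate (not isolated)
6 | (2S,3S)-2-[(1S)-1-hydroxyprop-2-en-1-yl]-3-methyl-3-(3-methylbuta-1,3-dien-2-yl)cyclopentan-1-one | C=C[C@H](O)[C@@H]1[C@](C(=C)C(C)=C)(C)CCC1=O | intermediate
7 | isopropylmagnesium chloride | CC(C)[Mg]Cl | starting material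
8 | (1R,2S,3S)-2-[(1S)-1-hydroxyprop-2-en-1-yl]-3-methyl-3-(3-methylbuta-1,3-dien-2-yl)-1-(propan-2-yl)cyclopentan-1-ol | C=C[C@H](O)[C@@H]1[C@](C(=C)C(C)=C)(C)CC[C@@]1(O)C(C)C | intermediate
9 | (1R,3aS,7S,7aS)-3a,5-dimethyl-4-methylidene-1-(propan-2-yl)-2,3,3a,4,7,7a-hexahydro-1H-indene-1,7-diol | C=C1C(C)=C[C@H](O)[C@@H]2[C@]1(C)CC[C@@]2(O)C(C)C | intermediate
10 | (1R,3aS,8S,8aS)-1,8-dihydroxy-3a,6-dimethyl-1-(propan-2-yl)-2,3,3a,5,8,8a-hexahydroazulen-4(1H)-one | O=C1CC(C)=C[C@H](O)[C@@H]2[C@]1(C)CC[C@@]2(O)C(C)C | intermediate (not isolated)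
11 | (1R,3aS,8S,8aS)-1,8-dihydroxy-3a,6-dimethyl-1-(propan-2-yl)-2,3,3a,7,8,8a-hexahydroazulen-4(1H)-one | O=C1C=C(C)C[C@H](O)[C@@H]2[C@]1(C)CC[C@@]2(O)C(C)C | intermediate
12 | N-tosylhydrazone of 11 (C=N geometry not defined) | Cc1ccc(cc1)S(=O)(=O)NN=C1C=C(C)C[C@H](O)[C@@H]2[C@]1(C)CC[C@@]2(O)C(C)C | intermediate (not isolated)
13 | (3R,3aS,4S,6R,8aR)-6,8a-dimethyl-3-(propan-2-yl)-1,2,3,3a,4,5,6,8a-octahydroazulene-3,4-diol | C1=C[C@H](C)C[C@H](O)[C@@H]2[C@]1(C)CC[C@@]2(O)C(C)C | intermediate
14 | benzaldehyde | O=Cc1ccccc1 | starting material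
15 | benzoyl bromide | O=C(Br)c1ccccc1 | intermediate (not isolated)
16 | (3R,3aS,4S,6R,8aR)-3-hydroxy-6,8a-dimethyl-3-(propan-2-yl)-1,2,3,3a,4,5,6,8a-octahydroazulen-4-yl benzoate | C1=C[C@H](C)C[C@H](OC(=O)c3ccccc3)[C@@H]2[C@]1(C)CC[C@@]2(O)C(C)C | intermediate
17 | 9α,10α-epoxide of 16 | O1[C@@H]2[C@H]1[C@H](C)C[C@H](OC(=O)c4ccccc4)[C@@H]3[C@]2(C)CC[C@@]3(O)C(C)C | intermediate
18 | (3R,3aS,4S,6R,7S,8S,8aS)-3,8-dihydroxy-6,8a-dimethyl-7-(phenylselanyl)-3-(propan-2-yl)decahydroazulen-4-yl benzoate | O[C@@H]1[C@@H]([Se]c5ccccc5)[C@H](C)C[C@H](OC(=O)c3ccccc3)[C@@H]2[C@]1(C)CC[C@@]2(O)C(C)C | intermediate (not isolated)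
19 | (3R,3aS,4S,8R,8aS)-3,8-dihydroxy-6,8a-dimethyl-3-(propan-2-yl)-1,2,3,3a,4,5,8,8a-octahydroazulen-4-yl benzoate | O[C@@H]1C=C(C)C[C@H](OC(=O)c3ccccc3)[C@@H]2[C@]1(C)CC[C@@]2(O)C(C)C | intermediate
20 | angelic acid, (Z)-2-methylbut-2-enoic acid | C/C=C(/C)C(=O)O | starting material
21 | (Z)-2-methylbut-2-enoic 2,4,6-trichlorobenzoic anhydride | C/C=C(/C)C(=O)OC(=O)c1c(Cl)cc(Cl)cc1Cl | intermediate (not isolated)
22 | CNP0397959.1 | C/C=C(/C)C(=O)O[C@@H]1C=C(C)C[C@H](OC(=O)c2ccccc2)[C@@H]2[C@]1(C)CC[C@@]2(O)C(C)C | target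

**Totals**
Total step count: 9. Longest linear sequence: 9.

**Steps most likely to fail**

Step 1. A dienylalane has not been used in this conjugate addition, and the aluminium enolate must then react cleanly with acrolein.
- The fallback sets out from 2 and comes back at 6. It builds the diene by cross-coupling after the addition instead of transferring it.
- Ethynyltrimethylsilane and iBu2AlH give the well-behaved silicon-substituted vinylalane diisobutyl[1-(trimethylsilyl)ethenyl]aluminium F1.
- The same copper–carbene addition to 2 gives the aluminium enolate F2, and acrolein gives the silylvinyl aldol F3.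
- Iododesilylation (NIS, hexafluoroisopropanol) gives the vinyl iodide aldol F4.
- Negishi coupling with isopropenylzinc bromide and Pd(PPh3)4 gives 6.

Step 2. A branched Grignard reagent on a hindered β-hydroxy ketone may enolise it, reduce it or trigger retro-aldol.
- The fallback sets out from 6 and comes back at 8. It removes the alkoxide from the problem.
- Et3SiOTf and 2,6-lutidine give the silyl ether ketone F5.
- The organocerium reagent from iPrLi and CeCl3 at −78 °C gives the silyl ether carbinol F6.
- Bu4NF gives 8.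

Step 4 (the new step). The allyl cation may be captured at C7, a spiro-epoxide may form, or the dienylic alcohol may solvolyse.
- The fallback uses known chemistry, sets out from 9 and comes back at 10, which DBU then converts to 11 as in the route.
- NBS, NaHCO3 and acetone–H2O at 0 °C give the bromohydrin F7. This is 1,2-addition with bromine at C9 and hydroxyl at C10.
- The established silver-promoted halohydrin semipinacol ring enlargement (AgBF4, 2,6-di-tert-butylpyridine, CH2Cl2, −40 °C) moves the alkenyl carbon C8 to C9 and gives 10.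

**Further compounds**
F1 | step 1 | diisobutyl[1-(trimethylsilyl)ethenyl]aluminium | C=C([Si](C)(C)C)[Al](CC(C)C)CC(C)C
F2 | step 1 | diisobutylaluminium enolate of 3-methyl-3-[1-(trimethylsilyl)ethenyl]cyclopentanone | C=C([Si](C)(C)C)[C@@]1(C)CCC(O[Al](CC(C)C)CC(C)C)=C1
F3 | step 1 | 2-(1-hydroxyprop-2-en-1-yl)-3-methyl-3-[1-(trimethylsilyl)ethenyl]cyclopentan-1-one (configured as 6) | C=C[C@H](O)[C@@H]1[C@](C(=C)[Si](C)(C)C)(C)CCC1=O
F4 | step 1 | 2-(1-hydroxyprop-2-en-1-yl)-3-(1-iodoethenyl)-3-methylcyclopentan-1-one (configured as 6) | C=C[C@H](O)[C@@H]1[C@](C(=C)I)(C)CCC1=O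
F5 | step 2 | triethylsilyl ether of 6 | C=C[C@H](O[Si](CC)(CC)CC)[C@@H]1[C@](C(=C)C(C)=C)(C)CCC1=O
F6 | step 2 | C6 triethylsilyl ether of 8 | C=C[C@H](O[Si](CC)(CC)CC)[C@@H]1[C@](C(=C)C(C)=C)(C)CC[C@@]1(O)C(C)C
F7 | step 4 | 4-(bromomethyl)-3a,5-dimethyl-1-(propan-2-yl)-2,3,3a,4,7,7a-hexahydro-1H-indene-1,4,7-triol (C10 hydroxyl α expected; this centre is lost again) | O[C@]1(CBr)C(C)=C[C@H](O)[C@@H]2[C@]1(C)CC[C@@]2(O)C(C)C
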